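**Plan**

1. All nine phenols are carried as benzyl ethers. The retrosynthesis opens the central dihydrofuran (unit 2; units 1–3 are counted from the styryl end, rings A–C are their benzo rings) at three bonds together: C3(unit 2)–C4(ring C), C2–C3 and C2–O.
2. This is possible because C3 of unit 2 is a CH between ring B, which bears the ring oxygen on the ortho carbon, and C4 of ring C. Ring B can therefore be an ortho-quinone methide with that C3 as its exocyclic carbon, ring C enters as an aryl nucleophile (its C4 is meta to both oxygens), and C2 with its aryl group enters as a benzylic sulfur ylide.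
3. Units 1 and 3 share one (2R,3R) 4-bromo-3-[3,5-bis(benzyloxy)phenyl]dihydrobenzofuran, made by the same kind of three-component union. The bromide itself becomes the ring-C Grignard; formylation of its resorcinol ring next to the C3 attachment starts ring B of the unit-1 fragment.
4. Forward order: dihydrofuran common to units 1 and 3 (step 7), ring-B aldehyde (step 8), stilbene by Heck coupling (step 9), ring-B phenol and Boc (steps 10, 11), dihydrofuran of unit 2 (step 15), debenzylation (step 16).
5. Stereochemistry: in each annulation the C2-symmetric sulfide of the ylide sets C2 (choice of the ylide face, then inversion on ring closure), and the anti course of the C–C bond formation sets C3 trans to it. (2R,5R)-2,5-Dimethylthiolane serves the (2R,3R) units 1 and 3, its enantiomer the (2S,3S) unit 2; the E alkene comes from the Heck reaction.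
6. Benzyl ethers replace methyl ethers so that the last step runs at −78 °C; a warm boron tribromide demethylation would risk addition of ring B to the protonated stilbene of unit 1.

Key step: step 15

Assumption: the 4-(benzyloxy)benzyl ylide of (2R,5R)-2,5-dimethylthiolane is taken to offer the same face of its ylide carbon to a quinone methide as it does to an aldehyde in epoxidation, which corresponds to 2R after ring closure; if the first annulation shows the opposite sense, the two enantiomeric sulfonium salts exchange their places in the route.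

**Route**

Step 1
Reactants: 1 1,3-bis(benzyloxy)-5-bromobenzene
Product: 2 2,4-bis(benzyloxy)-6-bromobenzaldehyde
Conditions: POCl3, DMF, 0 → 90 °C; NaOAc aq.
Reagents that add atoms: N,N-dimethylformamide, CN(C)C=O; water, O
Why: Vilsmeier–Haack formylation should go para to one benzyloxy group at the carbon between bromine and the other benzyloxy group, as is usual for 1-bromo-3,5-dialkoxybenzenes; the minor isomer formylated between the two ethers would be removed by crystallisation.

Step 2
Reactants: 2 2,4-bis(benzyloxy)-6-bromobenzaldehyde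
Product: 3 4-(benzyloxy)-2-bromo-6-hydroxybenzaldehyde
Conditions: MgBr2·OEt2, toluene/Et2O, 75 °C; 1 M HCl
Reagents that add atoms: none
Why: Chelation-controlled ether cleavage: magnesium bridges the aldehyde oxygen and the ortho ether oxygen and bromide removes that benzyl group only, leaving the para benzyl ether untouched.

Step 3
Reactants: 3 4-(benzyloxy)-2-bromo-6-hydroxybenzaldehyde
Product: 4 tert-butyl 5-(benzyloxy)-3-bromo-2-formylphenyl carbonate
Conditions: Boc2O, DMAP (cat.), i-Pr2NEt, THF, 0 °C → rt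
Reagents that add atoms: di-tert-butyl dicarbonate, CC(C)(C)OC(=O)OC(=O)OC(C)(C)C
Why: DMAP-catalysed O-acylation of the phenol gives the aryl tert-butyl carbonate that later serves as the internal leaving group for quinone methide release.

Step 4
Reactants: 5 (2S,5S)-hexane-2,5-diol
Product: 6 (2S,5S)-hexane-2,5-diyl dimethanesulfonate
Conditions: MsCl, Et3N, CH2Cl2, 0 °C
Reagents that add atoms: methanesulfonyl chloride, CS(=O)(=O)Cl
Why: O-Sulfonylation of both secondary alcohols leaves the two stereocentres untouched.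

Step 5
Reactants: 6 (2S,5S)-hexane-2,5-diyl dimethanesulfonate
Product: 7 (2R,5R)-2,5-dimethylthiolane
Conditions: Na2S·9H2O, DMSO, rt
Reagents that add atoms: sodium sulfide, [Na+].[Na+].[S-2]
Why: Double SN2 displacement by sulfide (the second a 5-exo-tet ring closure) inverts both carbons, so the (2S,5S) dimesylate should give the (2R,5R) thiolane.

Step 6
Reactants: 7 (2R,5R)-2,5-dimethylthiolane; 8 4-(benzyloxy)benzyl chloride
Product: 9 (2R,5R)-1-[4-(benzyloxy)benzyl]-2,5-dimethylthiolan-1-ium tetrafluoroborate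
Conditions: AgBF4, CH2Cl2, 0 °C → rt, dark
Reagents that add atoms: silver tetrafluoroborate, [Ag+].F[B-](F)(F)F
Why: Silver-assisted S-alkylation; the two lone pairs of the C2-symmetric sulfide are equivalent so one salt forms, and the non-nucleophilic counter-ion prevents dealkylation of the electron-rich benzylsulfonium ion.

Step 7
Reactants: 1 1,3-bis(benzyloxy)-5-bromobenzene; 4 tert-butyl 5-(benzyloxy)-3-bromo-2-formylphenyl carbonate; 9 (2R,5R)-1-[4-(benzyloxy)benzyl]-2,5-dimethylthiolan-1-ium tetrafluoroborate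
Product: 15 (2R,3R)-6-(benzyloxy)-2-[4-(benzyloxy)phenyl]-3-[3,5-bis(benzyloxy)phenyl]-4-bromo-2,3-dihydro-1-benzofuran, via arylmagnesium bromide 10 (not isolated), via sulfonium ylide 11 (not isolated), via magnesium alkoxide 12 (not isolated), via o-quinone methide 13 (not isolated), via betaine 14 (not isolated)
Conditions: 1, Mg, I2 (cat.), THF, 50 °C; 4 (1.0 equiv), THF, −78 °C; then ylide from 9, LiN(SiMe3)2, THF, −78 °C; −78 → 0 °C; NH4Cl aq.
Reagents that add atoms: none
Why: Proposed new method: Grignard 10 adds to the aldehyde of 4, alkoxide 12 takes the Boc group from the neighbouring phenol oxygen and expels tert-butyl carbonate to release o-quinone methide 13, ylide 11 adds to its exocyclic carbon, and the phenoxide of betaine 14 displaces the sulfide (5-exo-tet, inversion), so that the ylide face left open by the sulfide gives C2 (R) and the anti addition gives the trans C3 (R); the closest known reaction types are the Grignard-triggered release of o-quinone methides from O-Boc salicylaldehydes (so far trapped by a second organometallic or an enol ether) and the (4+1) annulation of sulfonium ylides with o-quinone methides set free by base from o-hydroxybenzyl sulfones.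

Step 8
Reactants: 15 (2R,3R)-6-(benzyloxy)-2-[4-(benzyloxy)phenyl]-3-[3,5-bis(benzyloxy)phenyl]-4-bromo-2,3-dihydro-1-benzofuran
Product: 16 2,4-bis(benzyloxy)-6-{(2R,3R)-6-(benzyloxy)-2-[4-(benzyloxy)phenyl]-4-bromo-2,3-dihydro-1-benzofuran-3-yl}benzaldehyde
Conditions: POCl3 (1.5 equiv), DMF, 0 → 45 °C; NaOAc aq.
Reagents that add atoms: N,N-dimethylformamide, CN(C)C=O; water, O
Why: Vilsmeier–Haack formylation of a 5-alkylresorcinol diether goes ortho to the alkyl carbon and para to an ether oxygen, and the pendant 3,5-bis(benzyloxy)phenyl ring (the future ring B) should react first because its open positions are activated by two ether oxygens and the benzylic carbon, whereas those of the bromine-bearing benzo ring are meta to its alkyl carbon and ortho or para to bromine and would need the higher temperature of step 1; the monoalkoxy aryl ring is inert, the stereocentres are not touched, and any isomer formylated between the two ethers would be removed by chromatography.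

Step 9
Reactants: 16 2,4-bis(benzyloxy)-6-{(2R,3R)-6-(benzyloxy)-2-[4-(benzyloxy)phenyl]-4-bromo-2,3-dihydro-1-benzofuran-3-yl}benzaldehyde; 17 4-(benzyloxy)styrene
Product: 18 2,4-bis(benzyloxy)-6-{(2R,3R)-6-(benzyloxy)-2-[4-(benzyloxy)phenyl]-4-[(E)-2-[4-(benzyloxy)phenyl]ethenyl]-2,3-dihydro-1-benzofuran-3-yl}benzaldehyde
Conditions: Pd(P(t-Bu)3)2 (5 mol%), Cy2NMe, 1,4-dioxane, 90 °C
Reagents that add atoms: none
Why: Mizoroki–Heck coupling: the zerovalent palladium complex of a bulky electron-rich phosphine inserts into the hindered C4–Br bond, and syn insertion of the styrene with syn β-hydride elimination should give the E stilbene while aldehyde and benzyl ethers stay inert.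

Step 10
Reactants: 18 2,4-bis(benzyloxy)-6-{(2R,3R)-6-(benzyloxy)-2-[4-(benzyloxy)phenyl]-4-[(E)-2-[4-(benzyloxy)phenyl]ethenyl]-2,3-dihydro-1-benzofuran-3-yl}benzaldehyde
Product: 19 4-(benzyloxy)-2-{(2R,3R)-6-(benzyloxy)-2-[4-(benzyloxy)phenyl]-4-[(E)-2-[4-(benzyloxy)phenyl]ethenyl]-2,3-dihydro-1-benzofuran-3-yl}-6-hydroxybenzaldehyde
Conditions: MgBr2·OEt2, toluene/Et2O, 70 °C; cold 1 M HCl
Reagents that add atoms: none
Why: The same chelation-controlled debenzylation as in step 2 frees only the ring-B oxygen ortho to the aldehyde, and this mild Lewis acid should not touch the stilbene or the dihydrofuran.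

Step 11
Reactants: 19 4-(benzyloxy)-2-{(2R,3R)-6-(benzyloxy)-2-[4-(benzyloxy)phenyl]-4-[(E)-2-[4-(benzyloxy)phenyl]ethenyl]-2,3-dihydro-1-benzofuran-3-yl}-6-hydroxybenzaldehyde
Product: 20 tert-butyl 5-(benzyloxy)-3-{(2R,3R)-6-(benzyloxy)-2-[4-(benzyloxy)phenyl]-4-[(E)-2-[4-(benzyloxy)phenyl]ethenyl]-2,3-dihydro-1-benzofuran-3-yl}-2-formylphenyl carbonate
Conditions: Boc2O, DMAP (cat.), i-Pr2NEt, THF, 0 °C → rt
Reagents that add atoms: di-tert-butyl dicarbonate, CC(C)(C)OC(=O)OC(=O)OC(C)(C)C
Why: DMAP-catalysed O-acylation of the chelated phenol, as in step 3, installs the carbonate needed for quinone methide release on ring B.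

Step 12
Reactants: 21 (2R,5R)-hexane-2,5-diol
Product: 22 (2R,5R)-hexane-2,5-diyl dimethanesulfonate
Conditions: MsCl, Et3N, CH2Cl2, 0 °C
Reagents that add atoms: methanesulfonyl chloride, CS(=O)(=O)Cl
Why: O-Sulfonylation as in step 4, in the enantiomeric series.

Step 13
Reactants: 22 (2R,5R)-hexane-2,5-diyl dimethanesulfonate
Product: 23 (2S,5S)-2,5-dimethylthiolane
Conditions: Na2S·9H2O, DMSO, rt
Reagents that add atoms: sodium sulfide, [Na+].[Na+].[S-2]
Why: Double SN2 displacement with inversion at both carbons, as in step 5, should give the (2S,5S) thiolane.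

Step 14
Reactants: 23 (2S,5S)-2,5-dimethylthiolane; 8 4-(benzyloxy)benzyl chloride
Product: 24 (2S,5S)-1-[4-(benzyloxy)benzyl]-2,5-dimethylthiolan-1-ium tetrafluoroborate
Conditions: AgBF4, CH2Cl2, 0 °C → rt, dark
Reagents that add atoms: silver tetrafluoroborate, [Ag+].F[B-](F)(F)F
Why: Silver-assisted S-alkylation as in step 6.

Step 15
Reactants: 15 (2R,3R)-6-(benzyloxy)-2-[4-(benzyloxy)phenyl]-3-[3,5-bis(benzyloxy)phenyl]-4-bromo-2,3-dihydro-1-benzofuran; 20 tert-butyl 5-(benzyloxy)-3-{(2R,3R)-6-(benzyloxy)-2-[4-(benzyloxy)phenyl]-4-[(E)-2-[4-(benzyloxy)phenyl]ethenyl]-2,3-dihydro-1-benzofuran-3-yl}-2-formylphenyl carbonate; 24 (2S,5S)-1-[4-(benzyloxy)benzyl]-2,5-dimethylthiolan-1-ium tetrafluoroborate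
Product: 31 nona-O-benzyl miyabenol A, via aryllithium 25 (not isolated), via arylmagnesium bromide 26 (not isolated), via sulfonium ylide 27 (not isolated), via magnesium alkoxide 28 (not isolated), via o-quinone methide 29 (not isolated), via betaine 30 (not isolated)
Conditions: 15, t-BuLi (2 equiv), THF, −78 °C; MgBr2·OEt2, −78 → −40 °C; 20 (1.0 equiv), THF, −78 °C; then ylide from 24, LiN(SiMe3)2, THF, −78 °C; −78 → 0 °C; NH4Cl aq.
Reagents that add atoms: none
Why: Proposed new method: Grignard 26 adds to the aldehyde of 20; in alkoxide 28 the Boc group moves from the neighbouring phenol oxygen to the alkoxide and tert-butyl carbonate leaves, which turns ring B into o-quinone methide 29 whose exocyclic carbon (C3 of unit 2) carries ring C; ylide 27 adds to that carbon, ring B re-aromatises to the phenoxide of betaine 30, and this oxygen displaces the sulfide from the benzylic carbon. The closest known reaction types are the Grignard-triggered release of o-quinone methides from O-Boc salicylaldehydes, so far intercepted by a second organometallic or an enol ether, and the (4+1) annulation of sulfonium ylides with o-quinone methides liberated by base from o-hydroxybenzyl sulfones; their merger in one flask on two large fragments is new. The dihydrofuran of unit 2 closes by a 5-exo-tet O-alkylation with inversion at C2. C2 (S) is set by the face of the ylide carbon that the (2S,5S)-sulfide leaves open followed by that inversion, and C3 (S) by the anti course of the C–C bond formation that leads to the trans ring, so the reagent also decides which face of the methide is used while the two resident C3 centres flanking it can only reinforce or erode this choice. The step needs the Grignard to meet the aldehyde and not the carbonate or the methide, and the ylide to meet the methide and not the aldehyde: one equivalent of 26 at −78 °C should consume the aldehyde before the methide is released on warming, and 27 is introduced only after that. Attack at the exocyclic carbon is the only mode that restores the aromaticity of ring B, and ring C is brought in as an organometallic because its C4 is meta to both oxygens and would not react as an arene nucleophile.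

Step 16
Reactants: 31 nona-O-benzyl miyabenol A
Product: 32 miyabenol A
Conditions: BCl3 (excess), C6HMe5, CH2Cl2, −78 °C; MeOH/CHCl3 at −78 °C, then pH 7 phosphate buffer
Reagents that add atoms: none
Why: Lewis-acid debenzylation with pentamethylbenzene as a non-basic cation scavenger should cleave all nine aryl benzyl ethers at −78 °C, the benzyl cations ending on the scavenger and not on the electron-rich rings, while the low temperature and cold buffered quench keep the stilbene of unit 1 and the benzylic C2–O bonds of the trans dihydrofurans from acid-driven cyclisation.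

**Compound list**

1 | 1,3-bis(benzyloxy)-5-bromobenzene | Brc1cc(OCc2ccccc2)cc(OCc2ccccc2)c1 | starting material
2 | 2,4-bis(benzyloxy)-6-bromobenzaldehyde | O=Cc1c(Br)cc(OCc2ccccc2)cc1OCc1ccccc1 | intermediate
3 | 4-(benzyloxy)-2-bromo-6-hydroxybenzaldehyde | O=Cc1c(O)cc(OCc2ccccc2)cc1Br | intermediate
4 | tert-butyl 5-(benzyloxy)-3-bromo-2-formylphenyl carbonate | O=Cc1c(Br)cc(OCc2ccccc2)cc1OC(=O)OC(C)(C)C | intermediate
5 | (2S,5S)-hexane-2,5-diol | C[C@H](O)CC[C@H](C)O | starting material
6 | (2S,5S)-hexane-2,5-diyl dimethanesulfonate | C[C@H](OS(C)(=O)=O)CC[C@H](C)OS(C)(=O)=O | intermediate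
7 | (2R,5R)-2,5-dimethylthiolane | C[C@@H]1CC[C@@H](C)S1 | intermediate
8 | 4-(benzyloxy)benzyl chloride | ClCc1ccc(OCc2ccccc2)cc1 | starting material
9 | (2R,5R)-1-[4-(benzyloxy)benzyl]-2,5-dimethylthiolan-1-ium tetrafluoroborate | C[C@@H]1CC[C@@H](C)[S+]1Cc1ccc(OCc2ccccc2)cc1.F[B-](F)(F)F | intermediate
10 | 3,5-bis(benzyloxy)phenylmagnesium bromide | Br[Mg]c1cc(OCc2ccccc2)cc(OCc2ccccc2)c1 | intermediate (not isolated)
11 | [4-(benzyloxy)phenyl][(2R,5R)-2,5-dimethylthiolan-1-ium-1-yl]methanide (ylide of 9) | C[C@@H]1CC[C@@H](C)[S+]1[CH-]c1ccc(OCc2ccccc2)cc1 | intermediate (not isolated)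
12 | bromomagnesium [4-(benzyloxy)-2-bromo-6-(tert-butoxycarbonyloxy)phenyl][3,5-bis(benzyloxy)phenyl]methanolate (both configurations at the carbinol carbon) | Br[Mg]OC(c1cc(OCc2ccccc2)cc(OCc2ccccc2)c1)c1c(Br)cc(OCc2ccccc2)cc1OC(=O)OC(C)(C)C | intermediate (not isolated)
13 | (6E)-3-(benzyloxy)-6-[3,5-bis(benzyloxy)benzylidene]-5-bromocyclohexa-2,4-dien-1-one (aryl on the carbonyl side) | O=C1C=C(OCc2ccccc2)C=C(Br)/C1=C/c1cc(OCc2ccccc2)cc(OCc2ccccc2)c1 | intermediate (not isolated)
14 | 5-(benzyloxy)-3-bromo-2-{(1R,2S)-2-[4-(benzyloxy)phenyl]-1-[3,5-bis(benzyloxy)phenyl]-2-[(2R,5R)-2,5-dimethylthiolan-1-ium-1-yl]ethyl}phenolate (anti betaine) | [O-]c1cc(OCc2ccccc2)cc(Br)c1[C@@H](c1cc(OCc2ccccc2)cc(OCc2ccccc2)c1)[C@@H](c1ccc(OCc2ccccc2)cc1)[S+]1[C@H](C)CC[C@H]1C | intermediate (not isolated)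
15 | (2R,3R)-6-(benzyloxy)-2-[4-(benzyloxy)phenyl]-3-[3,5-bis(benzyloxy)phenyl]-4-bromo-2,3-dihydro-1-benzofuran (trans) | Brc1cc(OCc3ccccc3)cc2c1[C@@H](c1cc(OCc3ccccc3)cc(OCc3ccccc3)c1)[C@H](c1ccc(OCc3ccccc3)cc1)O2 | intermediate
16 | 2,4-bis(benzyloxy)-6-{(2R,3R)-6-(benzyloxy)-2-[4-(benzyloxy)phenyl]-4-bromo-2,3-dihydro-1-benzofuran-3-yl}benzaldehyde | Brc1cc(OCc3ccccc3)cc2c1[C@@H](c1cc(OCc3ccccc3)cc(OCc3ccccc3)c1C=O)[C@H](c1ccc(OCc3ccccc3)cc1)O2 | intermediate
17 | 4-(benzyloxy)styrene | C=Cc1ccc(OCc2ccccc2)cc1 | starting material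
18 | 2,4-bis(benzyloxy)-6-{(2R,3R)-6-(benzyloxy)-2-[4-(benzyloxy)phenyl]-4-[(E)-2-[4-(benzyloxy)phenyl]ethenyl]-2,3-dihydro-1-benzofuran-3-yl}benzaldehyde | c1ccccc1COc1ccc(/C=C/c2cc(OCc4ccccc4)cc3c2[C@@H](c2cc(OCc4ccccc4)cc(OCc4ccccc4)c2C=O)[C@H](c2ccc(OCc4ccccc4)cc2)O3)cc1 | intermediate
19 | 4-(benzyloxy)-2-{(2R,3R)-6-(benzyloxy)-2-[4-(benzyloxy)phenyl]-4-[(E)-2-[4-(benzyloxy)phenyl]ethenyl]-2,3-dihydro-1-benzofuran-3-yl}-6-hydroxybenzaldehyde | c1ccccc1COc1ccc(/C=C/c2cc(OCc4ccccc4)cc3c2[C@@H](c2cc(OCc4ccccc4)cc(O)c2C=O)[C@H](c2ccc(OCc4ccccc4)cc2)O3)cc1 | intermediate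
20 | tert-butyl 5-(benzyloxy)-3-{(2R,3R)-6-(benzyloxy)-2-[4-(benzyloxy)phenyl]-4-[(E)-2-[4-(benzyloxy)phenyl]ethenyl]-2,3-dihydro-1-benzofuran-3-yl}-2-formylphenyl carbonate (unit-1 fragment, O-Boc salicylaldehyde on ring B) | c1ccccc1COc1ccc(/C=C/c2cc(OCc4ccccc4)cc3c2[C@@H](c2cc(OCc4ccccc4)cc(OC(=O)OC(C)(C)C)c2C=O)[C@H](c2ccc(OCc4ccccc4)cc2)O3)cc1 | intermediate
21 | (2R,5R)-hexane-2,5-diol | C[C@@H](O)CC[C@@H](C)O | starting material
22 | (2R,5R)-hexane-2,5-diyl dimethanesulfonate | C[C@@H](OS(C)(=O)=O)CC[C@@H](C)OS(C)(=O)=O | intermediate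
23 | (2S,5S)-2,5-dimethylthiolane | C[C@H]1CC[C@H](C)S1 | intermediate
24 | (2S,5S)-1-[4-(benzyloxy)benzyl]-2,5-dimethylthiolan-1-ium tetrafluoroborate | C[C@H]1CC[C@H](C)[S+]1Cc1ccc(OCc2ccccc2)cc1.F[B-](F)(F)F | intermediate
25 | aryllithium of 15 (lithium at C4 in place of bromine, (2R,3R)) | [Li]c1cc(OCc3ccccc3)cc2c1[C@@H](c1cc(OCc3ccccc3)cc(OCc3ccccc3)c1)[C@H](c1ccc(OCc3ccccc3)cc1)O2 | intermediate (not isolated)
26 | unit-3 arylmagnesium bromide (MgBr at C4 of 15, (2R,3R)) | Br[Mg]c1cc(OCc3ccccc3)cc2c1[C@@H](c1cc(OCc3ccccc3)cc(OCc3ccccc3)c1)[C@H](c1ccc(OCc3ccccc3)cc1)O2 | intermediate (not isolated)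
27 | [4-(benzyloxy)phenyl][(2S,5S)-2,5-dimethylthiolan-1-ium-1-yl]methanide (ylide of 24) | C[C@H]1CC[C@H](C)[S+]1[CH-]c1ccc(OCc2ccccc2)cc1 | intermediate (not isolated)
28 | bromomagnesium alkoxide from addition of 26 to the aldehyde of 20 (carbinol carbon joins ring B and C4 of ring C, both configurations; units 1 and 3 as in 20 and 15) | c1ccccc1COc1ccc(/C=C/c2cc(OCc4ccccc4)cc3c2[C@@H](c2cc(OCc4ccccc4)cc(OC(=O)OC(C)(C)C)c2C(O[Mg]Br)c2cc(OCc4ccccc4)cc5c2[C@@H](c2cc(OCc4ccccc4)cc(OCc4ccccc4)c2)[C@H](c2ccc(OCc4ccccc4)cc2)O5)[C@H](c2ccc(OCc4ccccc4)cc2)O3)cc1 | intermediate (not isolated)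
29 | o-quinone methide of ring B: 3-(benzyloxy)cyclohexa-2,4-dien-1-one carrying unit 1 (through its C3) at C5 and the (Z)-arylmethylidene of ring C (through its C4) at C6, aryl on the carbonyl side | c1ccccc1COc1ccc(/C=C/c2cc(OCc4ccccc4)cc3c2[C@@H](C2=CC(OCc4ccccc4)=CC(=O)/C2=C\c2cc(OCc4ccccc4)cc5c2[C@@H](c2cc(OCc4ccccc4)cc(OCc4ccccc4)c2)[C@H](c2ccc(OCc4ccccc4)cc2)O5)[C@H](c2ccc(OCc4ccccc4)cc2)O3)cc1 | intermediate (not isolated)
30 | anti betaine: ring-B phenolate whose ortho carbon bears the (1S,2R)-1-(ring C)-2-[4-(benzyloxy)phenyl]-2-[(2S,5S)-2,5-dimethylthiolan-1-ium-1-yl]ethyl group | c1ccccc1COc1ccc(/C=C/c2cc(OCc4ccccc4)cc3c2[C@@H](c2cc(OCc4ccccc4)cc([O-])c2[C@H](c2cc(OCc4ccccc4)cc5c2[C@@H](c2cc(OCc4ccccc4)cc(OCc4ccccc4)c2)[C@H](c2ccc(OCc4ccccc4)cc2)O5)[C@H](c2ccc(OCc4ccccc4)cc2)[S+]2[C@@H](C)CC[C@@H]2C)[C@H](c2ccc(OCc4ccccc4)cc2)O3)cc1 | intermediate (not isolated)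
31 | nona-O-benzyl miyabenol A (unit 1 2R,3R; unit 2 2S,3S; unit 3 2R,3R; E alkene) | c1ccccc1COc1ccc(/C=C/c2cc(OCc6ccccc6)cc3c2[C@@H](c2cc(OCc6ccccc6)cc4c2[C@H](c2cc(OCc6ccccc6)cc5c2[C@@H](c2cc(OCc6ccccc6)cc(OCc6ccccc6)c2)[C@H](c2ccc(OCc6ccccc6)cc2)O5)[C@@H](c2ccc(OCc6ccccc6)cc2)O4)[C@H](c2ccc(OCc6ccccc6)cc2)O3)cc1 | intermediate
32 | miyabenol A | Oc1ccc(/C=C/c2cc(O)cc3c2[C@@H](c2cc(O)cc4c2[C@H](c2cc(O)cc5c2[C@@H](c2cc(O)cc(O)c2)[C@H](c2ccc(O)cc2)O5)[C@@H](c2ccc(O)cc2)O4)[C@H](c2ccc(O)cc2)O3)cc1 | target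

**Step count and risks**

Total steps: 16. Longest linear sequence: 10 steps (1 → 2 → 3 → 4 → 15 → 16 → 18 → 19 → 20 → 31 → 32; steps 1, 2, 3, 7, 8, 9, 10, 11, 15, 16).

Steps most likely to fail:

1. Step 15. Two ortho-substituted partners may fail to combine. The quinone methide may be lost to paths faster than ylide attack (addition of a second Grignard, self-condensation, decay of the ylide before the methide is released). The sulfide and the resident stereocentres may also disagree on the face of the methide, which would erode the diastereoselectivity at unit 2. Fallback by known chemistry, which separates the addition from the methide release: setting out from 19 and 15, the phenol of 19 is deprotonated with i-PrMgCl (THF, −78 °C) and Grignard 26, made from 15 as in step 15, is added to give the diarylmethanol F1 with the ring-B phenol free. p-Toluenesulfinic acid in CH2Cl2 at room temperature should exchange the benzylic hydroxyl group and give the sulfone F2. Cs2CO3 in CH2Cl2 with salt 24 then releases the same quinone methide slowly by loss of sulfinate while the ylide forms in the same flask, which is the established base-mediated sulfonium-ylide (4+1) annulation, and the route is rejoined at 31.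

2. Step 7. The methide may be released too early and be captured by a second Grignard, the ylide may decay before the methide is available, or the sulfide may discriminate the ylide faces poorly and leave low enantiomeric purity in the bromide that feeds both halves of the molecule. Fallback by known chemistry: setting out from 3, addition of Grignard 10 (2.2 equiv, from 1; THF, 0 °C) to the free salicylaldehyde should give the diarylmethanol F3. p-Toluenesulfinic acid in CH2Cl2 converts it into the sulfone F4, and Cs2CO3 with salt 9 in CH2Cl2 at room temperature effects the known (4+1) annulation, rejoining the route at 15, which would be recrystallised if the enantiomeric purity needs raising.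

3. Step 8. Formylation may take place between the two benzyloxy groups of the pendant ring or on the bromine-bearing benzo ring instead of next to the C3 attachment, and the hindered position may react too slowly for a clean stop at one formyl group. Fallback that fixes the position of the formyl carbon by construction and relies on the union that step 7 has by then shown to work: setting out from 2, acetalisation (ethylene glycol, p-TsOH cat., toluene, Dean–Stark) gives 2-[2,4-bis(benzyloxy)-6-bromophenyl]-1,3-dioxolane F5. Bromine–lithium exchange (t-BuLi, 2 equiv, THF, −78 °C) gives the aryllithium F6, and MgBr2·OEt2 turns it into the arylmagnesium bromide F7. This is added to 4 at −78 °C to give the magnesium alkoxide F8, which on warming in the presence of ylide 11 (made again from 9 with LiN(SiMe3)2) releases the o-quinone methide F9; ylide addition gives the anti betaine F10, which closes to the dioxolane F11. Treatment with 1 M HCl in THF at room temperature frees the aldehyde, and the route is rejoined at 16.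

**Further compounds**

F1 | step 15 | diarylmethanol from 19 and 26: ring-B phenol free, carbinol carbon joining ring B and C4 of ring C (both configurations) | c1ccccc1COc1ccc(/C=C/c2cc(OCc4ccccc4)cc3c2[C@@H](c2cc(OCc4ccccc4)cc(O)c2C(O)c2cc(OCc4ccccc4)cc5c2[C@@H](c2cc(OCc4ccccc4)cc(OCc4ccccc4)c2)[C@H](c2ccc(OCc4ccccc4)cc2)O5)[C@H](c2ccc(OCc4ccccc4)cc2)O3)cc1
F2 | step 15 | sulfone of F1: benzylic hydroxyl replaced by 4-methylphenylsulfonyl (both configurations) | c1ccccc1COc1ccc(/C=C/c2cc(OCc4ccccc4)cc3c2[C@@H](c2cc(OCc4ccccc4)cc(O)c2C(c2cc(OCc4ccccc4)cc5c2[C@@H](c2cc(OCc4ccccc4)cc(OCc4ccccc4)c2)[C@H](c2ccc(OCc4ccccc4)cc2)O5)S(=O)(=O)c2ccc(C)cc2)[C@H](c2ccc(OCc4ccccc4)cc2)O3)cc1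
F3 | step 7 | 5-(benzyloxy)-2-{[3,5-bis(benzyloxy)phenyl](hydroxy)methyl}-3-bromophenol (racemic) | OC(c1cc(OCc2ccccc2)cc(OCc2ccccc2)c1)c1c(O)cc(OCc2ccccc2)cc1Br
F4 | step 7 | 5-(benzyloxy)-2-{[3,5-bis(benzyloxy)phenyl](4-methylphenylsulfonyl)methyl}-3-bromophenol (racemic) | Cc1ccc(cc1)S(=O)(=O)C(c1cc(OCc2ccccc2)cc(OCc2ccccc2)c1)c1c(O)cc(OCc2ccccc2)cc1Br
F5 | step 8 | 2-[2,4-bis(benzyloxy)-6-bromophenyl]-1,3-dioxolane | Brc1cc(OCc2ccccc2)cc(OCc2ccccc2)c1C1OCCO1
F6 | step 8 | [3,5-bis(benzyloxy)-2-(1,3-dioxolan-2-yl)phenyl]lithium | [Li]c1cc(OCc2ccccc2)cc(OCc2ccccc2)c1C1OCCO1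
F7 | step 8 | [3,5-bis(benzyloxy)-2-(1,3-dioxolan-2-yl)phenyl]magnesium bromide | Br[Mg]c1cc(OCc2ccccc2)cc(OCc2ccccc2)c1C1OCCO1
F8 | step 8 | bromomagnesium [4-(benzyloxy)-2-bromo-6-(tert-butoxycarbonyloxy)phenyl][3,5-bis(benzyloxy)-2-(1,3-dioxolan-2-yl)phenyl]methanolate (both configurations at the carbinol carbon) | Br[Mg]OC(c1cc(OCc2ccccc2)cc(OCc2ccccc2)c1C1OCCO1)c1c(Br)cc(OCc2ccccc2)cc1OC(=O)OC(C)(C)C
F9 | step 8 | (6E)-3-(benzyloxy)-6-[3,5-bis(benzyloxy)-2-(1,3-dioxolan-2-yl)benzylidene]-5-bromocyclohexa-2,4-dien-1-one (aryl on the carbonyl side) | O=C1C=C(OCc2ccccc2)C=C(Br)/C1=C/c1cc(OCc2ccccc2)cc(OCc2ccccc2)c1C1OCCO1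
F10 | step 8 | 5-(benzyloxy)-3-bromo-2-{(1R,2S)-2-[4-(benzyloxy)phenyl]-1-[3,5-bis(benzyloxy)-2-(1,3-dioxolan-2-yl)phenyl]-2-[(2R,5R)-2,5-dimethylthiolan-1-ium-1-yl]ethyl}phenolate (anti betaine) | [O-]c1cc(OCc2ccccc2)cc(Br)c1[C@@H](c1cc(OCc2ccccc2)cc(OCc2ccccc2)c1C1OCCO1)[C@@H](c1ccc(OCc2ccccc2)cc1)[S+]1[C@H](C)CC[C@H]1C
F11 | step 8 | 2-[2,4-bis(benzyloxy)-6-{(2R,3R)-6-(benzyloxy)-2-[4-(benzyloxy)phenyl]-4-bromo-2,3-dihydro-1-benzofuran-3-yl}phenyl]-1,3-dioxolane | Brc1cc(OCc3ccccc3)cc2c1[C@@H](c1cc(OCc3ccccc3)cc(OCc3ccccc3)c1C1OCCO1)[C@H](c1ccc(OCc3ccccc3)cc1)O2
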